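Reading at 2.0 d was the business of the meeting: how much of the substrate charged stands as product by then in Friday's, Wednesday's and Thursday's flasks, which differ in [enzyme].

| flask | substrate | enzyme | impurity | remark | time |
|---|---|---|---|---|---|
| south-west | 0.030 M | 12 µM | 3.9 µM | run made earlier |  |
| south | 0.040 M | 12 µM | 3.9 µM | run made earlier |  |
| Friday's | 0.020 M | 12 µM | 3.9 µM |  | 2.0 d |
| Wednesday's | 0.020 M | 16 µM | 3.9 µM |  | 2.0 d |
| Thursday's | 0.020 M | 20 µM | 3.9 µM |  | 2.0 d |

| run | time / h | substrate / % | complex / % | product / % |
|---|---|---|---|---|
| south-west | 2.50 | 94.9 | 0 | 3.1 |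
| south-west | 4.00 | 92.9 | 0 | 4.8 |
| south-west | 8.00 | 85.6 | 0.5 | 10.1 |
| south-west | 15.0 | 74.8 | 0 | 17.4 |
| south-west | 30.0 | 55.8 | 0 | 32.0 |
| south | 2.50 | 96.6 | 0.2 | 2.3 |
| south | 4.00 | 93.8 | 0.1 | 3.7 |
| south | 8.00 | 87.1 | 0 | 8.7 |
| south | 15.0 | 78.3 | 0.1 | 14.5 |
| south | 30.0 | 60.3 | 0 | 25.9 |

(scatter of a reading: 0.5 percentage points)

- which of these there is most of at the end, counted by the substrate in it, Friday's (substrate / product / complex)
- which of these there is most of at the end, counted by the substrate in it, Wednesday's (substrate / product / complex)
- which of these there is most of at the end, counted by the substrate in it, Thursday's (substrate / product / complex)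
- final amount of the leader among these, as a percentage of the substrate charged, in Friday's
- final amount of the leader among these, as a percentage of the substrate charged, in Wednesday's
- final amount of the leader among these, as a percentage of the substrate charged, in Thursday's

- steps thought possible: enzyme + impurity -> spent catalyst A; enzyme -> spent catalyst B; complex -> enzyme + product; substrate + enzyme <-> complex; substrate <-> dormant form
- no earlier run changes the charge of enzyme; that part of a forecast is a guess
- a reading of substrate is of its free form alone

The analyst opened with the mean of the curve. The south-west run made 9.60 mM of product in 30.0 h. But she would not divide that by the [enzyme] charged. Enzyme + impurity is a listed step and [impurity] stands below [enzyme], so impurity would be the limiting reagent of that step, and she counted as working enzyme the charge minus 3.9 µM, which leaves 8.10 µM. She granted that this was a guess, since no run changes the enzyme. Her quantity was the mean turnover, product made per hour per working enzyme: 39.5 h⁻¹ in the south-west run and 42.6 h⁻¹ in the south run.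

A colleague objected that a mean over 30.0 h carries the early hours into a reckoning for 2.0 d. The south-west turnover was 43.0 h⁻¹ up to 15.0 h and 36.0 h⁻¹ after it. Taking the later figure, the analyst reckoned 70.1% product for Friday's, and called it high: the two readings of [substrate] that bound that window average 19.6 mM, and Friday's flask starts at 20 mM and falls. On Wednesday's the same figure gives 105%, beyond the charge, so there the mean turnover has to drop further. On her count, working enzyme in Wednesday's is 1.49 times that in Friday's, where the bare charges give 1.33.

The forecast, which differs from her reckoning, put product ahead in each flask, at 59%, 72% and 80%, and said of the falling rate that it was “suggesting slow enzyme loss, perhaps 20% by 48 h”.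

Product leads in each flask, at 51.5%, 67.9% and 78.9%.

    enzyme + impurity → spent catalyst A (k = 598 L mol⁻¹ s⁻¹)
    enzyme → spent catalyst B (k = 8.65 × 10⁻⁶ s⁻¹)
    complex → enzyme + product (k = 0.0181 s⁻¹)
    substrate + enzyme ⇌ complex (K = 105 L mol⁻¹, k = 34.2 L mol⁻¹ s⁻¹)
    substrate ⇌ dormant form (K = 2.90, k = 1.54 × 10⁻⁶ s⁻¹)

The forecast falls within the tolerance for Wednesday's and Thursday's and stands 7.5 percentage points high for Friday's. In Friday's flask at 2.00 d, impurity stands at 0% of its own charge and spent catalyst A at 32.5% of the enzyme charged, beside the 32.5% that the charges give. Spent catalyst B in Friday's flask stands at 34.0% of the enzyme charged, where the forecast wrote of 20% enzyme loss. Mean turnover over 2.0 d, on her count of working enzyme, comes to 26.5 h⁻¹ in Friday's, 23.4 h⁻¹ in Wednesday's and 20.4 h⁻¹ in Thursday's. Friday's flask read at 30 h has the south-west hours and working enzyme, so 39.5 h⁻¹ reckons 48.0% product there; it gives 39.1%.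

Readings and results come from a simulation for substances that don't exist; the scatter is artificial.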